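Carried on as it began, the elm run would have reacted more substrate than its partner allows: the left-handed product readings can be read as a power of time, and that power puts the loss at 50 min above the ceiling.

the same everywhere: left-handed substrate 12 mM; right-handed substrate 12 mM; precatalyst 13 µM
- elm: partner 12 mM (fed, over 50 min); protic impurity 0.60 mM; run made earlier; the fed solution adds 0.25 times the starting volume
- flask: partner 12.0 mM (fed, over 50 min); protic impurity 1.20 mM; the fed solution adds 0.25 times the starting volume; time 50 min

- elm (time / min: left-handed substrate / %, right-handed substrate / %, left-handed product / %): 3.00: 49.6, 49.7, 0; 6.00: 50.1, 49.9, 0.3; 10.0: 48.9, 49.4, 1.6; 12.0: 48.8, 49.4, 1.9; 15.0: 47.3, 48.5, 2.7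

(readings scatter by 0.3 percentage points)

- catalyst is single-handed; left-handed substrate and right-handed substrate are mirror images of each other, charged as a racemate, each of them at the stated concentration
- every charge counts on the volume at the start, and the solution that is fed holds the whole dose
- what was read earlier has a scatter of 0.3 percentage points, one standard deviation
- steps under discussion: partner + catalyst + left-handed substrate -> catalyst + left-handed product; partner + catalyst + right-handed substrate -> catalyst + right-handed product; left-handed substrate <-> right-handed substrate; partner + protic impurity -> quenched reagent; precatalyst -> catalyst
- an excess is the difference of the two amounts in percent of their sum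
- an excess is below zero if the other one leads
- no earlier run changes the charge of protic impurity; that part of a forecast is a guess

* part of the left-handed substrate and right-handed substrate charged together that has reacted at 50 min
* excess of left-handed product over right-handed product in the product at 50 min
* excess of right-handed substrate over left-handed substrate among what is left of the two at 50 min

From the left-handed product in elm at 6.00 min and 15.0 min I read the power as 2.40. The substrates in elm had lost 4.20% at 15.0 min, so the power carried to 50 min gives 75.4%. But the partner is the limiting reagent in the flask, as in elm: 12.0 mM against 24.0 mM of substrate allows 50.0%. I therefore reckoned with the hold-up time instead, the partner standing in the flask divided by the rate at which it is used. I set the impurity aside, since no earlier run varies it; that was a guess.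

Standing in elm at 15.0 min, fed minus used, on the starting volume: c(partner) = 2.59 mM

Way one, rate from the readings at 10.0 min and 15.0 min: 0.120 mM/min, hold-up 21.6 min

Way two, rate from the power, n × used ÷ time: hold-up 16.1 min

They parted. Way one rests on a difference of 2.5 percentage points with a scatter of 0.6 points, so I took way two, though its power leans on a reading of 0.3%.

First round: conversion = ceiling × (1 − hold-up ÷ dosing time) = 33.9%

Second round: by the power, the take-up grows by 1.61, and the thinner substrate multiplies it by 0.690, so I reckoned the hold-up as 14.4 min and conversion as 35.6%

That is my number, above the forecast. The forecast, which held that “coupling, not feed, limits the rate”, gave 28%, with eP 38% and eS 14%.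

The flask gave 36.8%, eP 49.1% and eS 10.1%.

    partner + catalyst + left-handed substrate → catalyst + left-handed product (k = 33000 /M²/s)
    partner + catalyst + right-handed substrate → catalyst + right-handed product (k = 10000 /M²/s)
    left-handed substrate ⇌ right-handed substrate (k = 5.50 × 10⁻⁴ /s)
    partner + protic impurity → quenched reagent (k = 0.0210 /M/s)
    precatalyst → catalyst (k = 2.20 × 10⁻⁴ /s)

In this flask the step from partner and impurity barely moved the conversion. My second hold-up over the dosing time puts 28.9% of the partner charge still standing at the end, and the flask held 25% of its charge. The neighbour with 7.2 mM of partner has a ceiling of 30.0%. The same first hold-up gives 20.3%, and the second round gives 22.8%. Computed, that flask reached 23.1%.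

(All runs come from a simulation on assumed constants, noise included.)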